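The trans-decalin is disconnected at the ring-fusion bond C5–C10 and at C3–C4, so both rings come from one open chain. The route exploits the C1 carbonyl of ring A: it makes C10 an α-keto radical site and C3 the β-carbon of an (E)-chlorovinyl ketone, while C4=C5 is the proximal alkene of a geranyl unit that already carries the C4 methyl and the side chain. A silane-mediated radical cascade on an acyclic α-bromo ketone closes ring B (C10→C5, 6-exo) and ring A (C4→C3, 6-endo), setting C3, C4, C5 and C10 under control of C9, the only defined stereocentre present, which comes from an Evans conjugate addition.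

Key step: step 13

Remark: atom numbers are those of the decalin (C1–C10 in the rings, C11 on C9, C12 on C8) and are used for all intermediates. The configuration at C10 before the key step is immaterial, because C10 becomes a planar radical.

Step 1
Reactants: 1 geranyl bromide; 2 propargyl alcohol
Product: 3 (5E)-6,10-dimethylundeca-5,9-dien-2-yn-1-ol
Conditions: CuI, K2CO3, NaI, DMF, rt
Reagents that add atoms: none
Why: Copper-mediated alkynylation of a primary allylic bromide (the copper acetylide of 2 attacks the CH2Br carbon without allylic transposition) joins C6 to C7 and leaves the E alkene untouched; no stereocentre is formed.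

Step 2
Reactants: 3 (5E)-6,10-dimethylundeca-5,9-dien-2-yn-1-ol
Product: 5 (2Z,5E)-2-iodo-6,10-dimethylundeca-2,5,9-trien-1-ol, via alkenylstannane 4 (not isolated)
Conditions: Bu3SnH, [(C5Me5)RuCl]4 (cat.), CH2Cl2, rt; then I2, 0 °C
Reagents that add atoms: iodine, II
Why: Hydroxyl-directed ruthenium-catalysed trans-hydrostannation places tin on the alkyne carbon next to the carbinol with H and Sn anti, and iododestannylation with retention gives the Z-iodide in which iodine (the future C8–C9 bond) is cis to the C6 chain, as ring B requires.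

Step 3
Reactants: 5 (2Z,5E)-2-iodo-6,10-dimethylundeca-2,5,9-trien-1-ol
Product: 6 (2Z,5E)-2-iodo-6,10-dimethylundeca-2,5,9-trienal
Conditions: MnO2, CH2Cl2, rt
Reagents that add atoms: none
Why: Allylic alcohol oxidation with MnO2 is selective for the activated primary alcohol and does not touch the alkenes or the vinyl iodide.

Step 4
Reactants: 6 (2Z,5E)-2-iodo-6,10-dimethylundeca-2,5,9-trienal
Product: 7 2-[(1Z,4E)-1-iodo-5,9-dimethyldeca-1,4,8-trien-1-yl]-1,3-dioxolane
Conditions: HOCH2CH2OH, PPTS (cat.), benzene, reflux, Dean–Stark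
Reagents that add atoms: ethane-1,2-diol, OCCO
Why: Acid-catalysed acetalisation with azeotropic removal of water masks C12 at the aldehyde oxidation level for the rest of the route, and PPTS is too weak an acid to isomerise the skipped triene.

Step 5
Reactants: 8 (S)-4-benzyloxazolidin-2-one; 9 acryloyl chloride
Product: 10 (S)-3-acryloyl-4-benzyloxazolidin-2-one
Conditions: n-BuLi, THF, −78 °C; then 9, −78 to 0 °C
Reagents that add atoms: none
Why: N-Acylation of the lithiated oxazolidinone by the acid chloride puts the chiral auxiliary on the future C1–C10–C9 unit.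

Step 6
Reactants: 10 (S)-3-acryloyl-4-benzyloxazolidin-2-one; 11 allyl tert-butyldimethylsilyl ether
Product: 12 (S)-4-benzyl-3-[(E)-4-(tert-butyldimethylsilyloxy)but-2-enoyl]oxazolidin-2-one
Conditions: second-generation Hoveyda–Grubbs catalyst RuCl2(H2IMes)(=CH-C6H4-2-O-i-Pr) (5 mol %), 11 (3 equiv), CH2Cl2, 40 °C
Reagents that add atoms: none
Why: Olefin cross-metathesis between the electron-poor acryloyl imide and an excess of the terminal allyl ether gives the E-enoyl imide with loss of ethylene and adds C11 with its oxygen.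

Step 7
Reactants: 7 2-[(1Z,4E)-1-iodo-5,9-dimethyldeca-1,4,8-trien-1-yl]-1,3-dioxolane; 12 (S)-4-benzyl-3-[(E)-4-(tert-butyldimethylsilyloxy)but-2-enoyl]oxazolidin-2-one
Product: 14 (S)-4-benzyl-3-[(3R,4E,7E)-3-(tert-butyldimethylsilyloxymethyl)-4-(1,3-dioxolan-2-yl)-8,12-dimethyltrideca-4,7,11-trienoyl]oxazolidin-2-one (C9 and C6 cis across C7=C8), via alkenylmagnesium chloride 13 (not isolated)
Conditions: 7, i-PrMgCl·LiCl, THF, −20 to 0 °C; then CuBr·SMe2 (0.3 equiv), 12, THF/Me2S, −40 to −10 °C; aq. NH4Cl
Reagents that add atoms: none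
Why: Iodine–magnesium exchange retains the alkene geometry, and copper-catalysed conjugate addition of the alkenyl Grignard to the magnesium-chelated s-cis enoyl imide takes place on the face opposite the benzyl group (auxiliary-controlled Evans-type 1,4-addition), setting C9 with the R configuration found in the target.

Step 8
Reactants: 14 conjugate adduct
Product: 15 (S)-4-benzyl-3-[(2S,3R,4E,7E)-3-(tert-butyldimethylsilyloxymethyl)-4-(1,3-dioxolan-2-yl)-2,8,12-trimethyltrideca-4,7,11-trienoyl]oxazolidin-2-one
Conditions: NaN(SiMe3)2, THF, −78 °C; MeI, −78 to −40 °C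
Reagents that add atoms: iodomethane, CI
Why: Evans alkylation of the chelated Z-enolate with MeI anti to the benzyl group introduces the C10 methyl as a single diastereomer; this centre is later erased, so its configuration does not matter.

Step 9
Reactants: 15 methylated imide
Product: 16 (2S,3R,4E,7E)-3-(tert-butyldimethylsilyloxymethyl)-4-(1,3-dioxolan-2-yl)-N-methoxy-N,2,8,12-tetramethyltrideca-4,7,11-trienamide
Conditions: MeNH(OMe)·HCl, AlMe3, CH2Cl2, −10 °C to rt
Reagents that add atoms: N,O-dimethylhydroxylamine hydrochloride, CNOC.Cl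
Why: Transamination of the imide with the aluminium amide formed from AlMe3 and the amine hydrochloride gives the Weinreb amide and releases the auxiliary 8 for reuse.

Step 10
Reactants: 16 Weinreb amide; 17 (E)-1,2-bis(tributylstannyl)ethene
Product: 19 (1E,4S,5R,6E,9E)-5-(tert-butyldimethylsilyloxymethyl)-6-(1,3-dioxolan-2-yl)-4,10,14-trimethyl-1-(tributylstannyl)pentadeca-1,6,9,13-tetraen-3-one, via stannylvinyllithium 18 (not isolated)
Conditions: 17, n-BuLi, THF, −78 °C; then 16, −78 to −40 °C; aq. NH4Cl
Reagents that add atoms: none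
Why: Tin–lithium exchange on 17 gives the E-vinyllithium with retention, and its addition to the Weinreb amide stops at the chelated tetrahedral intermediate, so the E-enone forms on work-up (Weinreb ketone synthesis) and C2 and C3 are in place.

Step 11
Reactants: 19 β-stannyl enone
Product: 20 (1E,4S,5R,6E,9E)-1-chloro-5-(tert-butyldimethylsilyloxymethyl)-6-(1,3-dioxolan-2-yl)-4,10,14-trimethylpentadeca-1,6,9,13-tetraen-3-one
Conditions: CuCl2 (2.2 equiv), THF, 0 °C to rt
Reagents that add atoms: copper dichloride, Cl[Cu]Cl
Why: Chlorodestannylation of the alkenylstannane by CuCl2 proceeds with retention of the E geometry and without acid, so the dioxolane and the silyl ether survive and the (E)-β-chlorovinyl ketone is obtained.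

Step 12
Reactants: 20 (E)-β-chlorovinyl ketone
Product: 22 C10-bromo derivative of 20 (4-bromo-1-chloro ketone; both epimers at the new C–Br centre; C9 and all alkenes unchanged), via silyl dienol ether 21 (not isolated)
Conditions: Me3SiOTf, i-Pr2NEt, CH2Cl2, −78 to −20 °C; then NBS, THF, −78 °C
Reagents that add atoms: N-bromosuccinimide, O=C1CCC(=O)N1Br
Why: Soft enolisation can occur only towards C10 (the other α-carbon is vinylic), and the cross-conjugated silyl dienol ether is brominated by NBS at its nucleophilic terminus C10 (α-bromination via a silyl enol ether); both C10 epimers lead to the same radical.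

Step 13
Reactants: 22 α-bromo (E)-β-chlorovinyl ketone
Product: 23 trans-decalone: 3β-chloro-9β-(tert-butyldimethylsilyloxymethyl)-8-(1,3-dioxolan-2-yl)-4β,10β-dimethyl-4α-(4-methylpent-3-enyl)-5α-H-decal-7-en-1-one
Conditions: (Me3Si)3SiH (1.2 equiv) and AIBN (0.2 equiv) added over 8 h by syringe pump, benzene (0.005 M), 80 °C
Reagents that add atoms: none
Why: (Me3Si)3Si• abstracts bromine to give the tertiary α-keto radical at C10, which adds 6-exo-trig to C5 of the electron-rich C4=C5 alkene (ring B), and the tertiary C4 radical so formed adds 6-endo-trig to C3, the β-carbon of the (E)-chlorovinyl ketone (ring A), before the C2 α-keto radical takes hydrogen from the silane; the closest known reaction type is the stannane- or silane-mediated tandem radical cyclisation of α-halo ketones onto alkenes and enones. C9 controls C10 and C5: allylic 1,3-strain keeps C9–H in the plane of the acyl-substituted radical, so ring B closes through a half-chair with the acyl group, the C11 arm and the new C4 arm equatorial and the C10 methyl axial (trans ring fusion, 9β,10β). C3 follows from the E geometry of the chlorovinyl ketone, which puts chlorine equatorial (3β) in the chair-like closure of ring A, and at the freely rotating C4 radical the methyl, smaller than the homoprenyl chain, should take the axial site syn to the C10 methyl (4β-methyl). The step needs cyclisation to outrun hydrogen transfer to the C10 and C4 radicals, which high dilution and slow addition of the silane should secure. It also needs the chlorine to survive, which is expected because the equatorial C3–Cl bond lies near the nodal plane of the C2 radical (poor overlap for β-scission) while hydrogen transfer from the silane is fast.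

Step 14
Reactants: 23 silyl ether decalone
Product: 24 3β-chloro-8-(1,3-dioxolan-2-yl)-9β-(hydroxymethyl)-4β,10β-dimethyl-4α-(4-methylpent-3-enyl)-5α-H-decal-7-en-1-one
Conditions: HF·pyridine, pyridine, THF, 0 °C
Reagents that add atoms: none
Why: Fluoride-mediated cleavage of the primary silyl ether under buffered conditions that neither eliminate HCl from the β-chloro ketone (the equatorial chloride is poorly aligned for E1cB) nor hydrolyse the dioxolane.

Step 15
Reactants: 24 γ-hydroxy ketone
Product: 25 3β-chloro-8-(1,3-dioxolan-2-yl)-9β-(hydroxymethyl)-4β,10β-dimethyl-4α-(4-methylpent-3-enyl)-5α-H-decal-7-en-1α-ol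
Conditions: Me4NBH(OAc)3, MeCN/AcOH, −20 °C
Reagents that add atoms: none
Why: Hydroxyl-directed reduction (Saksena–Evans): the C11 alkoxytriacetoxyborate delivers hydride intramolecularly to the β-face of the C1 ketone, which lies peri to C11 across C10, so the axial 1α-alcohol is formed, while the reagent alone does not reduce ketones.

Step 16
Reactants: 25 1α,11-diol
Product: 26 3β-chloro-8-(1,3-dioxolan-2-yl)-1α-hydroxy-4β,10β-dimethyl-4α-(4-methylpent-3-enyl)-5α-H-decal-7-ene-9β-carbaldehyde
Conditions: TEMPO (10 mol %), PhI(OAc)2, CH2Cl2, rt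
Reagents that add atoms: none
Why: Oxoammonium (TEMPO) oxidation with PhI(OAc)2 converts the primary C11 alcohol to the aldehyde far faster than the hindered axial secondary C1 alcohol, and no lactol or lactone can form because C12 is still an acetal.

Step 17
Reactants: 26 hydroxy aldehyde acetal
Product: 27 target CNP0155449.1, 3β-chloro-1α-hydroxy-4β,10β-dimethyl-4α-(4-methylpent-3-enyl)-5α-H-decal-7-ene-8,9β-dicarbaldehyde
Conditions: PPTS, acetone/H2O, rt
Reagents that add atoms: water, O
Why: Mild acid-catalysed hydrolysis of the dioxolane of an enal releases the C12 aldehyde, and the conditions are kept mild and short to avoid epimerisation at C9.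

Compound list
1 | geranyl bromide, (2E)-1-bromo-3,7-dimethylocta-2,6-diene | CC(C)=CCC/C(C)=C/CBr | starting material
2 | propargyl alcohol | C#CCO | starting material
3 | (5E)-6,10-dimethylundeca-5,9-dien-2-yn-1-ol | CC(C)=CCC/C(C)=C/CC#CCO | intermediate
4 | (2Z,5E)-6,10-dimethyl-2-(tributylstannyl)undeca-2,5,9-trien-1-ol | OC/C([Sn](CCCC)(CCCC)CCCC)=C/C/C=C(\C)CCC=C(C)C | intermediate
5 | (2Z,5E)-2-iodo-6,10-dimethylundeca-2,5,9-trien-1-ol | OC/C(I)=C/C/C=C(\C)CCC=C(C)C | intermediate
6 | (2Z,5E)-2-iodo-6,10-dimethylundeca-2,5,9-trienal | O=C/C(I)=C/C/C=C(\C)CCC=C(C)C | intermediate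
7 | 2-[(1Z,4E)-1-iodo-5,9-dimethyldeca-1,4,8-trien-1-yl]-1,3-dioxolane | C1COC(O1)/C(I)=C/C/C=C(\C)CCC=C(C)C | intermediate
8 | (S)-4-benzyloxazolidin-2-one | O=C1N[C@@H](Cc2ccccc2)CO1 | starting material
9 | acryloyl chloride | C=CC(Cl)=O | starting material
10 | (S)-3-acryloyl-4-benzyloxazolidin-2-one | C=CC(=O)N1[C@@H](Cc2ccccc2)COC1=O | intermediate
11 | allyl tert-butyldimethylsilyl ether | C=CCO[Si](C)(C)C(C)(C)C | starting material
12 | (S)-4-benzyl-3-[(E)-4-(tert-butyldimethylsilyloxy)but-2-enoyl]oxazolidin-2-one | CC(C)(C)[Si](C)(C)OC/C=C/C(=O)N1[C@@H](Cc2ccccc2)COC1=O | intermediate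
13 | alkenylmagnesium chloride of 7 (MgCl in place of I, geometry retained) | Cl[Mg]/C(=C\C/C=C(\C)CCC=C(C)C)C1OCCO1 | intermediate
14 | conjugate adduct, (3R) imide (C9 set) | O=C(C[C@@H](CO[Si](C)(C)C(C)(C)C)/C(=C\C/C=C(\C)CCC=C(C)C)C1OCCO1)N1[C@@H](Cc2ccccc2)COC1=O | intermediate
15 | (2S,3R) α-methyl imide | O=C([C@@H](C)[C@@H](CO[Si](C)(C)C(C)(C)C)/C(=C\C/C=C(\C)CCC=C(C)C)C1OCCO1)N1[C@@H](Cc2ccccc2)COC1=O | intermediate
16 | (2S,3R) Weinreb amide | CON(C)C(=O)[C@@H](C)[C@@H](CO[Si](C)(C)C(C)(C)C)/C(=C\C/C=C(\C)CCC=C(C)C)C1OCCO1 | intermediate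
17 | (E)-1,2-bis(tributylstannyl)ethene | CCCC[Sn](CCCC)(CCCC)/C=C/[Sn](CCCC)(CCCC)CCCC | starting material
18 | (E)-2-(tributylstannyl)vinyllithium | [Li]/C=C/[Sn](CCCC)(CCCC)CCCC | intermediate
19 | (E)-β-stannylvinyl ketone | CCCC[Sn](CCCC)(CCCC)/C=C/C(=O)[C@@H](C)[C@@H](CO[Si](C)(C)C(C)(C)C)/C(=C\C/C=C(\C)CCC=C(C)C)C1OCCO1 | intermediate
20 | (E)-β-chlorovinyl ketone | Cl/C=C/C(=O)[C@@H](C)[C@@H](CO[Si](C)(C)C(C)(C)C)/C(=C\C/C=C(\C)CCC=C(C)C)C1OCCO1 | intermediate
21 | trimethylsilyl dienol ether of 20 (C1=C10, either geometry) | Cl/C=C/C(O[Si](C)(C)C)=C(C)[C@@H](CO[Si](C)(C)C(C)(C)C)/C(=C\C/C=C(\C)CCC=C(C)C)C1OCCO1 | intermediate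
22 | C10-bromo ketone (both C10 epimers) | Cl/C=C/C(=O)C(C)(Br)[C@@H](CO[Si](C)(C)C(C)(C)C)/C(=C\C/C=C(\C)CCC=C(C)C)C1OCCO1 | intermediate
23 | trans-decalone with 3β-Cl, 11-OTBS, 12-dioxolane | CC(C)=CCC[C@]1(C)[C@@H](Cl)CC(=O)[C@]2(C)[C@@H](CO[Si](C)(C)C(C)(C)C)C(C3OCCO3)=CC[C@@H]12 | intermediate
24 | 11-hydroxy decalone | CC(C)=CCC[C@]1(C)[C@@H](Cl)CC(=O)[C@]2(C)[C@@H](CO)C(C3OCCO3)=CC[C@@H]12 | intermediate
25 | 1α,11-diol | CC(C)=CCC[C@]1(C)[C@@H](Cl)C[C@H](O)[C@]2(C)[C@@H](CO)C(C3OCCO3)=CC[C@@H]12 | intermediate
26 | 1α-hydroxy 11-aldehyde, 12-dioxolane | CC(C)=CCC[C@]1(C)[C@@H](Cl)C[C@H](O)[C@]2(C)[C@@H](C=O)C(C3OCCO3)=CC[C@@H]12 | intermediate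
27 | CNP0155449.1 | CC(C)=CCC[C@]1(C)[C@@H](Cl)C[C@H](O)[C@]2(C)[C@@H](C=O)C(C=O)=CC[C@@H]12 | target

Total step count: 17. Longest linear sequence: 15 steps (steps 1–4 and 7–17).

Steps most likely to fail

Step 13. Hydrogen may be transferred to the C10 radical, from the silane or from the doubly allylic C6–H, before ring B closes, and the freely rotating C4 radical may close ring A with weak facial discrimination. The fallback sets out from 22 and comes back at 23. The cascade would be run as a copper-catalysed bromine-atom-transfer cyclisation with no hydrogen donor present (CuBr with tris(2-pyridylmethyl)amine, cat. AIBN, 1,2-dichloroethane, 80 °C), so that the C10 radical can only cyclise or return to 22. The chain would end by bromine transfer to C2 and give the 2-bromo decalone F1. The C2 bromine would then be removed in a separate reduction ((Me3Si)3SiH, Et3B, air, toluene, 0 °C) to give 23.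

Step 7. Transfer of the hindered α-acetal alkenyl group may be slow, the alkenylmetal may be lost by β-elimination of the acetal oxygen, and facial selectivity on the auxiliary may erode. The fallback sets out from 7 and comes back at 16. Iodide 7 would be converted (i-PrMgCl·LiCl, then 2-isopropoxy-4,4,5,5-tetramethyl-1,3,2-dioxaborolane) into the pinacol boronate F2. A rhodium-catalysed asymmetric 1,4-addition to furan-2(5H)-one (Hayashi–Miyaura reaction; Rh(acac)(C2H4)2, (R)-BINAP, KOH, dioxane/H2O) should give the (R)-β-alkenyl lactone F3, with C9 set by the ligand. Methylation trans to the C9 substituent (LiN(i-Pr)2, MeI, THF, −78 °C) would give the methyl lactone F4. Opening with MeNH(OMe)·HCl/AlMe3 would give the hydroxy Weinreb amide F5, and silylation (TBSCl, imidazole) returns to 16.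

Step 15. Hydride delivery through the seven-membered alkoxyborate arrangement may be too slow, so that the ketone is left or is attacked from the more open α-face to give the equatorial 1β-alcohol. The fallback sets out from 23 and comes back at 25. The silyl ether would be kept and the ketone reduced under steric approach control with LiBH(s-Bu)3 (THF, −78 °C). By analogy with 3-oxo-4,4-dimethyl terpenoids, this reagent should attack equatorially and give the axial 1α-alcohol F6. Desilylation (HF·pyridine, THF, 0 °C) then gives 25.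

Further compounds
F1 | step 13 | 2-bromo derivative of 23 (C2 epimers) | CC(C)=CCC[C@]1(C)[C@@H](Cl)C(Br)C(=O)[C@]2(C)[C@@H](CO[Si](C)(C)C(C)(C)C)C(C3OCCO3)=CC[C@@H]12
F2 | step 7 | pinacol boronate of 7 (Bpin in place of I, geometry retained) | CC1(C)OB(OC1(C)C)/C(=C\C/C=C(\C)CCC=C(C)C)C2OCCO2
F3 | step 7 | (R)-β-alkenyl-γ-butyrolactone (C9 set) | O=C1C[C@@H](CO1)/C(=C\C/C=C(\C)CCC=C(C)C)C2OCCO2
F4 | step 7 | trans-α-methyl-β-alkenyl-γ-butyrolactone | O=C1[C@@H](C)[C@@H](CO1)/C(=C\C/C=C(\C)CCC=C(C)C)C2OCCO2
F5 | step 7 | hydroxy Weinreb amide (16 without the silyl group) | CON(C)C(=O)[C@@H](C)[C@@H](CO)/C(=C\C/C=C(\C)CCC=C(C)C)C1OCCO1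
F6 | step 15 | 1α-alcohol of 23 (silyl ether retained) | CC(C)=CCC[C@]1(C)[C@@H](Cl)C[C@H](O)[C@]2(C)[C@@H](CO[Si](C)(C)C(C)(C)C)C(C3OCCO3)=CC[C@@H]12
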